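The plan rests on cutting the C13–C14 bond of the cyclopentane (C13–C17). In the target, C13 bears the (11Z)-alkenyl arm and sits next to oxygenated C14 of the C14/C15 oxirane. This homoallylic array is the signature of γ-attack by a C11-borylated C12=C13 allyl unit on a C14 aldehyde. One intramolecular allylboration therefore closes the five-membered ring, forms C13–C14, fixes C13 and C14, and turns the C11 stereocentre into the 11Z alkene. Its precursor is an open-chain α-chloro aldehyde (C14=O, C15–Cl, C18–Cl) tethered through C16–C17 to an (11R,12E)-allyl pinacol boronate carrying the full C1–C20 chain, released in the flask from its primary alcohol.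

Key step: step 18

Remark: atom labels C1–C20 in the text are those of the target chain (ring C13–C17, oxirane C14/C15, chloride on C18); systematic names of open-chain intermediates carry their own locants.
Remark: the aldehyde cannot be stored next to the allylboronate, so the C14 oxygen travels as a triethylsilyl ether through the copper steps and the aldehyde is made in the flask; the carbonate before borylation has to be the (11Z,13R) isomer.
Remark: the descriptors of aldehyde 29 (11R, 12E, 15R, 17R, 18S) and chlorohydrin 31 were checked against the target (13S, 14R, 15S, 17R, 18S) and the chair model; they agree and no correction was needed.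
Assumption: the (2S,5S) amine of step 8 and the (S,S) ruthenium catalyst of step 11 are taken to give 15R and 13S by the usual shielding models; if the sense were opposite, the mirror-image catalyst would be used.

Step 1
Reactants: 1 methyl hex-5-ynoate; 2 4-chlorobut-2-yn-1-ol
Product: 3 methyl 10-hydroxydeca-5,8-diynoate
Conditions: CuI, NaI, Cs2CO3, DMF, rt
Reagents that add atoms: none
Why: Copper-mediated coupling of a terminal alkyne with a propargylic halide (chloride exchanged for iodide in the flask) gives the skipped diyne by SN2 attack of the copper acetylide, and the free hydroxyl is tolerated.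

Step 2
Reactants: 3 methyl 10-hydroxydeca-5,8-diynoate
Product: 4 methyl 10-bromodeca-5,8-diynoate
Conditions: CBr4, PPh3, CH2Cl2, 0 °C
Reagents that add atoms: tetrabromomethane, BrC(Br)(Br)Br
Why: Appel bromination converts the primary propargylic alcohol into the bromide under neutral conditions that leave the base-sensitive skipped diyne untouched.

Step 3
Reactants: 5 hex-5-enoyl chloride; 6 (S)-4-benzyloxazolidin-2-one
Product: 7 (S)-4-benzyl-3-(hex-5-enoyl)oxazolidin-2-one
Conditions: Et3N, DMAP (cat.), CH2Cl2, 0 °C to rt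
Reagents that add atoms: none
Why: DMAP-catalysed N-acylation of the oxazolidinone with the acid chloride installs the auxiliary on the future C13 carbonyl; C2 of the acyl chain is the future C17 and the terminal alkene masks C14.

Step 4
Reactants: 7 (S)-4-benzyl-3-(hex-5-enoyl)oxazolidin-2-one; 8 propanal
Product: 11 (S)-4-benzyl-3-[(2S,3R)-2-(but-3-en-1-yl)-3-hydroxypentanoyl]oxazolidin-2-one, via dibutylboron (Z)-enolate 9 (not isolated), via boron aldolate 10 (not isolated)
Conditions: Bu2BOTf, i-Pr2NEt, CH2Cl2, −78 to 0 °C; 8, −78 to 0 °C; then pH 7 buffer, MeOH, H2O2, 0 °C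
Reagents that add atoms: none
Why: Evans syn-aldol reaction: the (Z)-boron enolate 9 adds to propanal through a Zimmerman–Traxler chair whose open face is fixed by the benzyl group of the auxiliary, setting C17 and the C18 carbinol (2S,3R, syn), and oxidative work-up frees 11 from aldolate 10.

Step 5
Reactants: 11 (S)-4-benzyl-3-[(2S,3R)-2-(but-3-en-1-yl)-3-hydroxypentanoyl]oxazolidin-2-one
Product: 12 (2S,3R)-2-(but-3-en-1-yl)-3-hydroxy-N-methoxy-N-methylpentanamide
Conditions: MeNHOMe·HCl, AlMe3, CH2Cl2, −10 °C to rt; aq. Rochelle salt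
Reagents that add atoms: N,O-dimethylhydroxylamine hydrochloride, CNOC.Cl
Why: Weinreb transamidation with the aluminium amide, assisted by the free β-hydroxyl, exchanges the auxiliary for the N-methoxy-N-methyl amide without touching C17 or C18.

Step 6
Reactants: 12 (2S,3R)-2-(but-3-en-1-yl)-3-hydroxy-N-methoxy-N-methylpentanamide
Product: 13 (2R,3S)-2-(but-3-en-1-yl)-3-chloro-N-methoxy-N-methylpentanamide
Conditions: PPh3, NCS, THF, 0 °C to rt
Reagents that add atoms: N-chlorosuccinimide, O=C1CCC(=O)N1Cl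
Why: Appel-type deoxychlorination: chloride displaces the phosphorus-activated hydroxyl by SN2 with inversion, turning the syn-aldol carbinol into the 18S chloride anti to the C16 branch, and the weakly acidic amide α-hydrogen limits elimination.

Step 7
Reactants: 13 (2R,3S)-2-(but-3-en-1-yl)-3-chloro-N-methoxy-N-methylpentanamide
Product: 14 (2R,3S)-3-chloro-N-methoxy-N-methyl-2-(3-oxopropyl)pentanamide
Conditions: OsO4 (cat.), NaIO4, 2,6-lutidine, dioxane/H2O, rt
Reagents that add atoms: osmium tetroxide, O=[Os](=O)(=O)=O; sodium periodate, [Na+].[O-]I(=O)(=O)=O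
Why: Lemieux–Johnson cleavage (dihydroxylation, then periodate scission) of the terminal alkene gives the C14 aldehyde with the C15 methylene next to it, and no stereocentre is involved.

Step 8
Reactants: 14 (2R,3S)-3-chloro-N-methoxy-N-methyl-2-(3-oxopropyl)pentanamide
Product: 16 (2R,3S)-3-chloro-2-[(2R)-2-chloro-3-hydroxypropyl]-N-methoxy-N-methylpentanamide, via α-chloro aldehyde 15 (not isolated)
Conditions: (2S,5S)-2,5-diphenylpyrrolidine (10 mol%), NCS, CH2Cl2, 0 °C to rt; then NaBH4, MeOH, 0 °C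
Reagents that add atoms: N-chlorosuccinimide, O=C1CCC(=O)N1Cl
Why: Enamine-catalysed α-chlorination: one phenyl group of the C2-symmetric amine screens a face of the enamine, so chlorine should be delivered to C15 with catalyst control (15R) regardless of remote C17, and borohydride reduces the labile aldehyde 15 at once to the configurationally stable 2-chloro-1-ol.

Step 9
Reactants: 16 (2R,3S)-3-chloro-2-[(2R)-2-chloro-3-hydroxypropyl]-N-methoxy-N-methylpentanamide
Product: 17 (2R,3S)-3-chloro-2-[(2R)-2-chloro-3-(triethylsilyloxy)propyl]-N-methoxy-N-methylpentanamide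
Conditions: TESCl, imidazole, CH2Cl2, 0 °C
Reagents that add atoms: chlorotriethylsilane, CC[Si](Cl)(CC)CC
Why: Silylation of the primary hydroxyl blocks lactonisation onto the amide and base-induced oxirane formation from the 2-chloro-1-ol in the later organometallic and copper steps.

Step 10
Reactants: 17 (2R,3S)-3-chloro-2-[(2R)-2-chloro-3-(triethylsilyloxy)propyl]-N-methoxy-N-methylpentanamide; 18 trimethylsilylacetylene
Product: 20 (4R,6R)-6-chloro-4-[(1S)-1-chloropropyl]-7-(triethylsilyloxy)-1-(trimethylsilyl)hept-1-yn-3-one, via lithium (trimethylsilyl)acetylide 19 (not isolated)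
Conditions: 18, n-BuLi, THF, −78 °C; then 17, −78 to −20 °C; aq. NH4Cl
Reagents that add atoms: none
Why: Weinreb ketone synthesis: acetylide 19 adds once to the N-methoxy amide and is too weak a base to enolise it, so C17 and the β-chloride on C18 survive and the alkyne carbons C11 and C12 are attached to C13.

Step 11
Reactants: 20 (4R,6R)-6-chloro-4-[(1S)-1-chloropropyl]-7-(triethylsilyloxy)-1-(trimethylsilyl)hept-1-yn-3-one
Product: 21 (3S,4R,6R)-6-chloro-4-[(1S)-1-chloropropyl]-7-(triethylsilyloxy)-1-(trimethylsilyl)hept-1-yn-3-ol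
Conditions: Ru[(S,S)-TsNCHPhCHPhNH](η6-p-cymene) (2 mol%), i-PrOH, rt
Reagents that add atoms: none
Why: Noyori asymmetric transfer hydrogenation under base-free conditions: the (S,S) ligand directs hydride to one ynone face, giving the (S)-propargylic alcohol at C13 by catalyst control without enolising the β-chlorinated C17.

Step 12
Reactants: 21 (3S,4R,6R)-6-chloro-4-[(1S)-1-chloropropyl]-7-(triethylsilyloxy)-1-(trimethylsilyl)hept-1-yn-3-ol
Product: 22 (3S,4R,6R)-6-chloro-4-[(1S)-1-chloropropyl]-7-(triethylsilyloxy)hept-1-yn-3-ol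
Conditions: K2CO3 (cat.), MeOH, 0 °C, short contact
Reagents that add atoms: none
Why: Methanolysis of the alkynyl C–Si bond (protodesilylation) is fast at 0 °C, where the triethylsilyl ether holds and the deprotonated C13 hydroxyl should not yet displace the C15 chloride.

Step 13
Reactants: 22 (3S,4R,6R)-6-chloro-4-[(1S)-1-chloropropyl]-7-(triethylsilyloxy)hept-1-yn-3-ol; 4 methyl 10-bromodeca-5,8-diynoate
Product: 23 methyl (13S,14R,16R)-16-chloro-14-[(1S)-1-chloropropyl]-13-hydroxy-17-(triethylsilyloxy)heptadeca-5,8,11-triynoate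
Conditions: CuI, NaI, Cs2CO3, DMF, rt
Reagents that add atoms: none
Why: Copper-mediated alkyne–propargyl halide coupling joins C11 to C10; the carbonate base is too weak to deprotonate the C13 hydroxyl, so neither O-alkylation nor attack on the secondary chlorides should compete.

Step 14
Reactants: 23 methyl (13S,14R,16R)-16-chloro-14-[(1S)-1-chloropropyl]-13-hydroxy-17-(triethylsilyloxy)heptadeca-5,8,11-triynoate
Product: 24 methyl (5Z,8Z,11Z,13R,14R,16R)-16-chloro-14-[(1S)-1-chloropropyl]-13-hydroxy-17-(triethylsilyloxy)heptadeca-5,8,11-trienoate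
Conditions: H2 (1 atm), Pd/CaCO3–Pb(OAc)2 (Lindlar catalyst), quinoline, EtOAc, rt
Reagents that add atoms: none
Why: Lindlar semi-hydrogenation adds hydrogen syn to each alkyne and gives the three Z alkenes; the alkyl chlorides and the silyl ether are inert, and the C13 descriptor changes from S to R only because the CIP priorities change.

Step 15
Reactants: 24 methyl (5Z,8Z,11Z,13R,14R,16R)-16-chloro-14-[(1S)-1-chloropropyl]-13-hydroxy-17-(triethylsilyloxy)heptadeca-5,8,11-trienoate
Product: 25 methyl (5Z,8Z,11Z,13R,14R,16R)-16-chloro-14-[(1S)-1-chloropropyl]-13-[(methoxycarbonyl)oxy]-17-(triethylsilyloxy)heptadeca-5,8,11-trienoate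
Conditions: ClCO2Me, pyridine, DMAP (cat.), CH2Cl2, 0 °C
Reagents that add atoms: methyl chloroformate, COC(Cl)=O
Why: O-acylation of the allylic alcohol with the chloroformate gives the methyl carbonate leaving group with retention at C13.

Step 16
Reactants: 25 methyl (5Z,8Z,11Z,13R,14R,16R)-16-chloro-14-[(1S)-1-chloropropyl]-13-[(methoxycarbonyl)oxy]-17-(triethylsilyloxy)heptadeca-5,8,11-trienoate; 26 bis(pinacolato)diboron
Product: 27 methyl (5Z,8Z,11R,12E,14R,16R)-16-chloro-14-[(1S)-1-chloropropyl]-11-(4,4,5,5-tetramethyl-1,3,2-dioxaborolan-2-yl)-17-(triethylsilyloxy)heptadeca-5,8,12-trienoate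
Conditions: CuCl (10 mol%), KOt-Bu (10 mol%), Xantphos (10 mol%), 26, THF, 0 °C to rt
Reagents that add atoms: none
Why: Copper-catalysed γ-selective allylic borylation: the boryl–copper species attacks C11 anti to the C13 carbonate in the conformer that keeps H13 in the plane of the (11Z)-alkene, so anti-SN2′ transfer from 13R gives the 11R boronate and the 12E alkene, while the methoxide released with CO2 renews the catalyst without stoichiometric base and spares the alkyl chlorides.

Step 17
Reactants: 27 methyl (5Z,8Z,11R,12E,14R,16R)-16-chloro-14-[(1S)-1-chloropropyl]-11-(4,4,5,5-tetramethyl-1,3,2-dioxaborolan-2-yl)-17-(triethylsilyloxy)heptadeca-5,8,12-trienoate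
Product: 28 methyl (5Z,8Z,11R,12E,14R,16R)-16-chloro-14-[(1S)-1-chloropropyl]-17-hydroxy-11-(4,4,5,5-tetramethyl-1,3,2-dioxaborolan-2-yl)heptadeca-5,8,12-trienoate
Conditions: PPTS (cat.), MeOH/CH2Cl2, 0 °C
Reagents that add atoms: none
Why: Mild acid-catalysed methanolysis removes the primary triethylsilyl ether without fluoride or base, so the allyl pinacol boronate and the 2-chloro-1-ol are preserved.

Step 18
Reactants: 28 methyl (5Z,8Z,11R,12E,14R,16R)-16-chloro-14-[(1S)-1-chloropropyl]-17-hydroxy-11-(4,4,5,5-tetramethyl-1,3,2-dioxaborolan-2-yl)heptadeca-5,8,12-trienoate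
Product: 31 methyl (5Z,8Z,11Z)-12-[(1S,2R,3R,5R)-3-chloro-5-[(1S)-1-chloropropyl]-2-hydroxycyclopentyl]dodeca-5,8,11-trienoate, via ω-oxo allylboronate 29 (not isolated), via cyclic O-boryl ether 30 (not isolated)
Conditions: Dess–Martin periodinane, NaHCO3, CH2Cl2 (dilute), 0 °C to rt; aq. NaHCO3/Na2S2O3
Reagents that add atoms: none
Why: Buffered Dess–Martin oxidation unveils aldehyde 29 without base-induced loss of the C15 configuration; its carbonyl oxygen then binds the tethered boron and C13 of the (12E)-allyl unit attacks C14 suprafacially through a closed six-membered chair (B, O, C14, C13, C12, C11) while boron leaves C11 and C11=C12 forms, and work-up hydrolyses borate 30. The closest known reaction type is the uncatalysed intramolecular allylboration of ω-oxo allylboronates to 2-alkenylcycloalkanols, combined with the Z-selective addition of α-substituted pinacol allylboronates and the allylation of α-chloro aldehydes. The cyclopentane (C13–C17) closes in a 5-exo-trig mode at the carbonyl carbon, the C15–C16–C17 tether spanning two equatorial sites of the chair, which places the C12 arm and the new C14–O bond trans. C13 is set by 1,3-transfer from C11, since with C10 axial (away from the pinacol methyl groups) the 11R centre exposes the C13 face that gives 13S and the 11Z alkene, and C14 (R) follows from the chair because the E alkene holds C17 equatorial. The step needs Z over E geometry and a single C13 face: the rival chair with C10 equatorial would attack the opposite face, forcing the C12 arm cis to the C18 side chain on C17 and the C15 chloride syn to the carbonyl oxygen, so the preset 17R and 15R centres reinforce the boronate-controlled path and leave the chloride trans to the C14 oxygen.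

Step 19
Reactants: 31 methyl (5Z,8Z,11Z)-12-[(1S,2R,3R,5R)-3-chloro-5-[(1S)-1-chloropropyl]-2-hydroxycyclopentyl]dodeca-5,8,11-trienoate
Product: 32 methyl (5Z,8Z,11Z)-12-[(1R,2S,3R,5S)-3-[(1S)-1-chloropropyl]-6-oxabicyclo[3.1.0]hexan-2-yl]dodeca-5,8,11-trienoate
Conditions: K2CO3, MeOH, 0 °C to rt
Reagents that add atoms: none
Why: Intramolecular Williamson closure (3-exo-tet): the deprotonated C14 hydroxyl displaces the trans, anti-periplanar C15 chloride with inversion (15R to 15S) to give the cis-fused oxirane, and methanol makes ester exchange degenerate.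

Compound list
1 | methyl hex-5-ynoate | C#CCCCC(=O)OC | starting material
2 | 4-chlorobut-2-yn-1-ol | OCC#CCCl | starting material
3 | methyl 10-hydroxydeca-5,8-diynoate | OCC#CCC#CCCCC(=O)OC | intermediate
4 | methyl 10-bromodeca-5,8-diynoate | BrCC#CCC#CCCCC(=O)OC | intermediate
5 | hex-5-enoyl chloride | C=CCCCC(Cl)=O | starting material
6 | (S)-4-benzyloxazolidin-2-one | O=C1OC[C@H](Cc2ccccc2)N1 | starting material
7 | (S)-4-benzyl-3-(hex-5-enoyl)oxazolidin-2-one | C=CCCCC(=O)N1[C@@H](Cc2ccccc2)COC1=O | intermediate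
8 | propanal | CCC=O | starting material
9 | (S)-4-benzyl-3-[(Z)-1-(dibutylboryloxy)hexa-1,5-dien-1-yl]oxazolidin-2-one | CCCCB(CCCC)O/C(=C\CCC=C)N1[C@@H](Cc2ccccc2)COC1=O | intermediate
10 | (S)-4-benzyl-3-[(2S,3R)-2-(but-3-en-1-yl)-3-(dibutylboryloxy)pentanoyl]oxazolidin-2-one | CC[C@@H](OB(CCCC)CCCC)[C@H](CCC=C)C(=O)N1[C@@H](Cc2ccccc2)COC1=O | intermediate
11 | (S)-4-benzyl-3-[(2S,3R)-2-(but-3-en-1-yl)-3-hydroxypentanoyl]oxazolidin-2-one | CC[C@@H](O)[C@H](CCC=C)C(=O)N1[C@@H](Cc2ccccc2)COC1=O | intermediate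
12 | (2S,3R)-2-(but-3-en-1-yl)-3-hydroxy-N-methoxy-N-methylpentanamide | CC[C@@H](O)[C@H](CCC=C)C(=O)N(C)OC | intermediate
13 | (2R,3S)-2-(but-3-en-1-yl)-3-chloro-N-methoxy-N-methylpentanamide | CC[C@H](Cl)[C@H](CCC=C)C(=O)N(C)OC | intermediate
14 | (2R,3S)-3-chloro-N-methoxy-N-methyl-2-(3-oxopropyl)pentanamide | CC[C@H](Cl)[C@H](CCC=O)C(=O)N(C)OC | intermediate
15 | (2R,3S)-3-chloro-2-[(2R)-2-chloro-3-oxopropyl]-N-methoxy-N-methylpentanamide | CC[C@H](Cl)[C@H](C[C@@H](Cl)C=O)C(=O)N(C)OC | intermediate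
16 | (2R,3S)-3-chloro-2-[(2R)-2-chloro-3-hydroxypropyl]-N-methoxy-N-methylpentanamide | CC[C@H](Cl)[C@H](C[C@@H](Cl)CO)C(=O)N(C)OC | intermediate
17 | (2R,3S)-3-chloro-2-[(2R)-2-chloro-3-(triethylsilyloxy)propyl]-N-methoxy-N-methylpentanamide | CC[C@H](Cl)[C@H](C[C@@H](Cl)CO[Si](CC)(CC)CC)C(=O)N(C)OC | intermediate
18 | trimethylsilylacetylene | C#C[Si](C)(C)C | starting material
19 | lithium (trimethylsilyl)acetylide | [Li]C#C[Si](C)(C)C | intermediate
20 | (4R,6R)-6-chloro-4-[(1S)-1-chloropropyl]-7-(triethylsilyloxy)-1-(trimethylsilyl)hept-1-yn-3-one | CC[C@H](Cl)[C@H](C[C@@H](Cl)CO[Si](CC)(CC)CC)C(=O)C#C[Si](C)(C)C | intermediate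
21 | (3S,4R,6R)-6-chloro-4-[(1S)-1-chloropropyl]-7-(triethylsilyloxy)-1-(trimethylsilyl)hept-1-yn-3-ol | CC[C@H](Cl)[C@H](C[C@@H](Cl)CO[Si](CC)(CC)CC)[C@H](O)C#C[Si](C)(C)C | intermediate
22 | (3S,4R,6R)-6-chloro-4-[(1S)-1-chloropropyl]-7-(triethylsilyloxy)hept-1-yn-3-ol | CC[C@H](Cl)[C@H](C[C@@H](Cl)CO[Si](CC)(CC)CC)[C@H](O)C#C | intermediate
23 | methyl (13S,14R,16R)-16-chloro-14-[(1S)-1-chloropropyl]-13-hydroxy-17-(triethylsilyloxy)heptadeca-5,8,11-triynoate | CC[C@H](Cl)[C@H](C[C@@H](Cl)CO[Si](CC)(CC)CC)[C@H](O)C#CCC#CCC#CCCCC(=O)OC | intermediate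
24 | methyl (5Z,8Z,11Z,13R,14R,16R)-16-chloro-14-[(1S)-1-chloropropyl]-13-hydroxy-17-(triethylsilyloxy)heptadeca-5,8,11-trienoate | CC[C@H](Cl)[C@H](C[C@@H](Cl)CO[Si](CC)(CC)CC)[C@H](O)/C=C\C/C=C\C/C=C\CCCC(=O)OC | intermediate
25 | methyl (5Z,8Z,11Z,13R,14R,16R)-16-chloro-14-[(1S)-1-chloropropyl]-13-[(methoxycarbonyl)oxy]-17-(triethylsilyloxy)heptadeca-5,8,11-trienoate | CC[C@H](Cl)[C@H](C[C@@H](Cl)CO[Si](CC)(CC)CC)[C@H](OC(=O)OC)/C=C\C/C=C\C/C=C\CCCC(=O)OC | intermediate
26 | bis(pinacolato)diboron | CC1(C)OB(OC1(C)C)B1OC(C)(C)C(C)(C)O1 | starting material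
27 | methyl (5Z,8Z,11R,12E,14R,16R)-16-chloro-14-[(1S)-1-chloropropyl]-11-(4,4,5,5-tetramethyl-1,3,2-dioxaborolan-2-yl)-17-(triethylsilyloxy)heptadeca-5,8,12-trienoate | CC[C@H](Cl)[C@H](C[C@@H](Cl)CO[Si](CC)(CC)CC)/C=C/[C@H](B1OC(C)(C)C(C)(C)O1)C/C=C\C/C=C\CCCC(=O)OC | intermediate
28 | methyl (5Z,8Z,11R,12E,14R,16R)-16-chloro-14-[(1S)-1-chloropropyl]-17-hydroxy-11-(4,4,5,5-tetramethyl-1,3,2-dioxaborolan-2-yl)heptadeca-5,8,12-trienoate | CC[C@H](Cl)[C@H](C[C@@H](Cl)CO)/C=C/[C@H](B1OC(C)(C)C(C)(C)O1)C/C=C\C/C=C\CCCC(=O)OC | intermediate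
29 | methyl (5Z,8Z,11R,12E,14R,16R)-16-chloro-14-[(1S)-1-chloropropyl]-17-oxo-11-(4,4,5,5-tetramethyl-1,3,2-dioxaborolan-2-yl)heptadeca-5,8,12-trienoate | O=C[C@H](Cl)C[C@@H]([C@@H](Cl)CC)/C=C/[C@H](B1OC(C)(C)C(C)(C)O1)C/C=C\C/C=C\CCCC(=O)OC | intermediate
30 | methyl (5Z,8Z,11Z)-12-[(1S,2R,3R,5R)-3-chloro-5-[(1S)-1-chloropropyl]-2-[(4,4,5,5-tetramethyl-1,3,2-dioxaborolan-2-yl)oxy]cyclopentyl]dodeca-5,8,11-trienoate | CC[C@H](Cl)[C@@H]1C[C@@H](Cl)[C@H](OB2OC(C)(C)C(C)(C)O2)[C@H]1/C=C\C/C=C\C/C=C\CCCC(=O)OC | intermediate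
31 | methyl (5Z,8Z,11Z)-12-[(1S,2R,3R,5R)-3-chloro-5-[(1S)-1-chloropropyl]-2-hydroxycyclopentyl]dodeca-5,8,11-trienoate | CC[C@H](Cl)[C@@H]1C[C@@H](Cl)[C@H](O)[C@H]1/C=C\C/C=C\C/C=C\CCCC(=O)OC | intermediate
32 | methyl (5Z,8Z,11Z)-12-[(1R,2S,3R,5S)-3-[(1S)-1-chloropropyl]-6-oxabicyclo[3.1.0]hexan-2-yl]dodeca-5,8,11-trienoate | CC[C@H](Cl)[C@@H]1C[C@@H]2O[C@@H]2[C@H]1/C=C\C/C=C\C/C=C\CCCC(=O)OC | target

Total step count: 19. Longest linear sequence: 17 steps (steps 3 to 19); steps 1 and 2 make the C1–C10 bromide that enters at step 13.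

Steps most likely to fail

Step 18. The α-substituted boronate may react through the chair with C10 equatorial or through a boat, which would erode the Z geometry and the facial control, or the C–B bond may be attacked while the alcohol is being oxidised. The fallback removes the α-substituent from the boron reagent and makes the Z alkene later from an alkyne. It sets out from alkyne 22 and comes back at chlorohydrin 31. Lindlar semi-hydrogenation of 22 would give the vinyl carbinol F1, and methyl chloroformate/pyridine its methyl carbonate F2. Copper-catalysed SN2′ borylation with 26 would give the primary (E)-allyl pinacol boronate F3, for which the carbinol configuration no longer matters, and PPTS/MeOH the free alcohol F4. Dess–Martin oxidation would pass through the aldehyde F5, which should cyclise as an unsubstituted (E)-allylboronate (the best-precedented case, trans-2-vinylcycloalkanol, face set by C17) to the vinyl chlorohydrin F6. TBSOTf/2,6-lutidine would give the silyl ether F7, OsO4/NaIO4 the ring aldehyde F8, and the Ohira–Bestmann reagent with K2CO3/MeOH the ethynylcyclopentane F9. Copper-mediated coupling with bromide 4 would give the triyne F10, Lindlar semi-hydrogenation the (5Z,8Z,11Z)-triene silyl ether F11, and HF·pyridine would release 31.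

Step 6. Activation of the hindered β-hydroxyl next to the amide may end in elimination toward the carbonyl, or in carbonyl participation and retention, instead of clean inversion. The fallback carries out the chlorination with C13 at the alcohol oxidation level. It sets out from aldol adduct 11 and comes back at chloro amide 13. LiBH4 would cleave the auxiliary to the diol F12, and TBSCl/imidazole would protect the primary hydroxyl as the silyl ether F13. The Appel reaction (PPh3, NCS) on this carbonyl-free substrate would give, with inversion, the chloride F14, and TBAF the chloro alcohol F15. TEMPO/PhI(OAc)2 in MeCN/H2O would give the β-chloro acid F16, which is coupled with MeNHOMe·HCl (EDC·HCl, HOBt, N-methylmorpholine) to 13.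

Step 14. Three alkynes hydrogenated in one flask may be over-reduced or may stall at ene-yne stages. The fallback reduces the diyne before the coupling so that a single alkyne is left for the last hydrogenation. It sets out from diynol 3 (with alkyne 22) and comes back at triene 24. Lindlar semi-hydrogenation of 3 would give the dienol F17, and CBr4/PPh3 the (Z)-allylic bromide F18. Copper-mediated SN2 coupling with 22 (CuI, NaI, Cs2CO3, DMF) would give the dienyne F19, whose lone alkyne next to the carbinol is then semi-hydrogenated to 24.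

Further compounds
F1 | step 18 | (3R,4R,6R)-6-chloro-4-[(1S)-1-chloropropyl]-7-(triethylsilyloxy)hept-1-en-3-ol | CC[C@H](Cl)[C@H](C[C@@H](Cl)CO[Si](CC)(CC)CC)[C@H](O)C=C
F2 | step 18 | (3R,4R,6R)-6-chloro-4-[(1S)-1-chloropropyl]-7-(triethylsilyloxy)hept-1-en-3-yl methyl carbonate | CC[C@H](Cl)[C@H](C[C@@H](Cl)CO[Si](CC)(CC)CC)[C@H](OC(=O)OC)C=C
F3 | step 18 | 2-[(2E,4R,6R)-6-chloro-4-[(1S)-1-chloropropyl]-7-(triethylsilyloxy)hept-2-en-1-yl]-4,4,5,5-tetramethyl-1,3,2-dioxaborolane | CC[C@H](Cl)[C@H](C[C@@H](Cl)CO[Si](CC)(CC)CC)/C=C/CB1OC(C)(C)C(C)(C)O1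
F4 | step 18 | (2R,4R,5E)-2-chloro-4-[(1S)-1-chloropropyl]-7-(4,4,5,5-tetramethyl-1,3,2-dioxaborolan-2-yl)hept-5-en-1-ol | CC[C@H](Cl)[C@H](C[C@@H](Cl)CO)/C=C/CB1OC(C)(C)C(C)(C)O1
F5 | step 18 | (2R,4R,5E)-2-chloro-4-[(1S)-1-chloropropyl]-7-(4,4,5,5-tetramethyl-1,3,2-dioxaborolan-2-yl)hept-5-enal | O=C[C@H](Cl)C[C@@H]([C@@H](Cl)CC)/C=C/CB1OC(C)(C)C(C)(C)O1
F6 | step 18 | (1R,2R,4R,5S)-2-chloro-4-[(1S)-1-chloropropyl]-5-ethenylcyclopentan-1-ol | CC[C@H](Cl)[C@@H]1C[C@@H](Cl)[C@H](O)[C@H]1C=C
F7 | step 18 | tert-butyl{[(1R,2R,4R,5S)-2-chloro-4-[(1S)-1-chloropropyl]-5-ethenylcyclopentyl]oxy}dimethylsilane | CC[C@H](Cl)[C@@H]1C[C@@H](Cl)[C@H](O[Si](C)(C)C(C)(C)C)[C@H]1C=C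
F8 | step 18 | (1S,2R,3R,5R)-2-(tert-butyldimethylsilyloxy)-3-chloro-5-[(1S)-1-chloropropyl]cyclopentane-1-carbaldehyde | CC[C@H](Cl)[C@@H]1C[C@@H](Cl)[C@H](O[Si](C)(C)C(C)(C)C)[C@H]1C=O
F9 | step 18 | tert-butyl{[(1R,2R,4R,5R)-2-chloro-4-[(1S)-1-chloropropyl]-5-ethynylcyclopentyl]oxy}dimethylsilane | CC[C@H](Cl)[C@@H]1C[C@@H](Cl)[C@H](O[Si](C)(C)C(C)(C)C)[C@H]1C#C
F10 | step 18 | methyl 12-[(1R,2R,3R,5R)-2-(tert-butyldimethylsilyloxy)-3-chloro-5-[(1S)-1-chloropropyl]cyclopentyl]dodeca-5,8,11-triynoate | CC[C@H](Cl)[C@@H]1C[C@@H](Cl)[C@H](O[Si](C)(C)C(C)(C)C)[C@H]1C#CCC#CCC#CCCCC(=O)OC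
F11 | step 18 | methyl (5Z,8Z,11Z)-12-[(1S,2R,3R,5R)-2-(tert-butyldimethylsilyloxy)-3-chloro-5-[(1S)-1-chloropropyl]cyclopentyl]dodeca-5,8,11-trienoate | CC[C@H](Cl)[C@@H]1C[C@@H](Cl)[C@H](O[Si](C)(C)C(C)(C)C)[C@H]1/C=C\C/C=C\C/C=C\CCCC(=O)OC
F12 | step 6 | (2R,3R)-2-(but-3-en-1-yl)pentane-1,3-diol | CC[C@@H](O)[C@H](CCC=C)CO
F13 | step 6 | (3R,4R)-4-[(tert-butyldimethylsilyloxy)methyl]oct-7-en-3-ol | CC[C@@H](O)[C@H](CCC=C)CO[Si](C)(C)C(C)(C)C
F14 | step 6 | tert-butyl{[(2R)-2-[(1S)-1-chloropropyl]hex-5-en-1-yl]oxy}dimethylsilane | CC[C@H](Cl)[C@H](CCC=C)CO[Si](C)(C)C(C)(C)C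
F15 | step 6 | (2R)-2-[(1S)-1-chloropropyl]hex-5-en-1-ol | CC[C@H](Cl)[C@H](CCC=C)CO
F16 | step 6 | (2R,3S)-2-(but-3-en-1-yl)-3-chloropentanoic acid | CC[C@H](Cl)[C@H](CCC=C)C(=O)O
F17 | step 14 | methyl (5Z,8Z)-10-hydroxydeca-5,8-dienoate | OC/C=C\C/C=C\CCCC(=O)OC
F18 | step 14 | methyl (5Z,8Z)-10-bromodeca-5,8-dienoate | BrC/C=C\C/C=C\CCCC(=O)OC
F19 | step 14 | methyl (5Z,8Z,13S,14R,16R)-16-chloro-14-[(1S)-1-chloropropyl]-13-hydroxy-17-(triethylsilyloxy)heptadeca-5,8-dien-11-ynoate | CC[C@H](Cl)[C@H](C[C@@H](Cl)CO[Si](CC)(CC)CC)[C@H](O)C#CC/C=C\C/C=C\CCCC(=O)OC
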